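## Retrosynthetic overview

1. The last step is global hydrogenolysis of eight benzyl ethers. All skeletal bonds, both esters and both stereocentres are in place before it.
2. The key disconnection cuts O1–C2 and C3–C4 together. It is a [4+2] cycloaddition between an o-quinone methide (A ring + C4) and an (E)-enol gallate (C2, C3, B ring, 3-O-gallate already attached). The E geometry gives 2,3-trans, and a chiral Brønsted acid gives (2R,3S).
3. The o-quinone methide comes from a C2v-symmetric 2,6-dihydroxybenzyl alcohol whose para oxygen already carries the 7-O-gallate. Either equivalent OH becomes O1 and the other remains as 5-OH, so no phenol differentiation is needed.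
4. That alcohol is made from phloroglucinol by formylation, para-selective galloylation and reduction. The enol gallate is made from 3,4-bis(benzyloxy)benzaldehyde by boron-Wittig olefination and Cu-catalysed C–O coupling with tribenzylgallic acid.
5. Ring order: all four benzene rings are bought. The pyran C ring is the only ring formed (step 6).

Assumption: the SMILES is read as (2R,3S), the (+)-catechin series; the sense of induction in step 6 cannot be derived from precedent, so the first run decides which of the two commercial catalyst enantiomers is used.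

## Route

**Step 1**
Reactants: 1 phloroglucinol
Product: 3 2,4,6-trihydroxybenzaldehyde, via aryl iminium chloride 2 (not isolated)
Conditions: POCl3 (1.2 equiv), DMF (1.2 equiv), EtOAc, 0 °C → rt; then H2O, rt → 40 °C
Reagents that add atoms: N,N-dimethylformamide CN(C)C=O; water O
Why: Vilsmeier–Haack formylation of a triply activated arene whose three C–H positions are equivalent, so there is no regiochemical issue, and the deactivating iminium group stops the reaction at mono-substitution.

**Step 2**
Reactants: 3 2,4,6-trihydroxybenzaldehyde (1.3 equiv); 4 3,4,5-tris(benzyloxy)benzoic acid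
Product: 6 4-formyl-3,5-dihydroxyphenyl 3,4,5-tris(benzyloxy)benzoate, via O-acylisourea 5 (not isolated)
Conditions: DIC (1.0 equiv), DMAP (0.15 equiv), THF, 0 °C → rt
Reagents that add atoms: none
Why: Steglich esterification under weak-base conditions acylates the para OH, which is the most acidic (a vinylogous acid) and unhindered, while the two ortho OH groups are hydrogen-bonded to and flanked by the formyl group, so the product keeps its mirror symmetry.

**Step 3**
Reactants: 6 4-formyl-3,5-dihydroxyphenyl 3,4,5-tris(benzyloxy)benzoate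
Product: 7 3,5-dihydroxy-4-(hydroxymethyl)phenyl 3,4,5-tris(benzyloxy)benzoate
Conditions: NaBH4 (1.2 equiv), THF–i-PrOH 10:1, −10 °C, 20 min; pH 7 phosphate buffer; cold work-up, crude used at once
Reagents that add atoms: none
Why: Chemoselective borohydride 1,2-reduction of the aldehyde is much faster than attack on the aryl ester, and the salicyl alcohol is held as a borate chelate until the neutral quench, which limits over-reduction and self-condensation.

**Step 4**
Reactants: 8 3,4-bis(benzyloxy)benzaldehyde; 9 bis(pinacolato)borylmethane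
Product: 12 (E)-2-[3,4-bis(benzyloxy)phenyl]ethenylboronic acid pinacol ester, via lithiated diborylmethane 10 (not isolated), via lithium diboryl alkoxide 11 (not isolated)
Conditions: LiTMP (1.1 equiv), 9 (1.1 equiv), THF, 0 °C, 5 min; then 8, −78 °C → rt; H2O
Reagents that add atoms: none
Why: Boron-Wittig olefination, in which the α-diboryl carbanion adds to the aldehyde and syn B–O elimination from the less crowded conformer gives the E-alkenyl boronate.

**Step 5**
Reactants: 12 (E)-2-[3,4-bis(benzyloxy)phenyl]ethenylboronic acid pinacol ester; 4 3,4,5-tris(benzyloxy)benzoic acid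
Product: 13 (E)-2-[3,4-bis(benzyloxy)phenyl]ethenyl 3,4,5-tris(benzyloxy)benzoate
Conditions: Cu(OTf)2 (20 mol %), DMAP (40 mol %), Et3N (1 equiv), 4 Å MS, O2 (1 atm), MeCN–CH2Cl2, 40 °C
Reagents that add atoms: none
Why: Chan–Lam–Evans oxidative C(sp2)–O coupling, known for alkenyl trifluoroborates and boroxines with carboxylic acids and for alkenyl pinacol boronates with other O-nucleophiles, proceeds with retention of alkene geometry, and the acetate-free copper source leaves the gallate as the only carboxylate.

**Step 6 (key step)**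
Reactants: 7 3,5-dihydroxy-4-(hydroxymethyl)phenyl 3,4,5-tris(benzyloxy)benzoate (1.3 equiv); 13 (E)-2-[3,4-bis(benzyloxy)phenyl]ethenyl 3,4,5-tris(benzyloxy)benzoate
Product: 15 (2R,3S)-2-[3,4-bis(benzyloxy)phenyl]-5-hydroxychromane-3,7-diyl bis[3,4,5-tris(benzyloxy)benzoate], via ortho-quinone methide 14 (not isolated)
Conditions: 3,3'-bis(2,4,6-triisopropylphenyl)-BINOL N-triflylphosphoramide (10 mol %, enantiomer chosen for the (2R,3S) product), 5 Å MS, CH2Cl2–toluene 1:1, −20 °C; 7 added over 8 h by syringe pump
Reagents that add atoms: none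
Why: Proposed new method: the acid dehydrates the C2v-symmetric, electron-rich benzylic alcohol 7 to the dearomatised o-quinone methide 14, which stays hydrogen-bonded/ion-paired to the chiral phosphoramide through its carbonyl oxygen and the flanking OH; the para-benzyloxy group of 13 makes the acyloxy-bearing alkene carbon the nucleophilic terminus, so an asynchronous inverse-electron-demand oxa-Diels–Alder reaction forms C4–C3 first and closes O1–C2 at the developing benzylic cation (flavan, not isoflavan, regiochemistry), suprafacial addition to the E-alkene (or the diequatorial preference if the process turns stepwise) gives 2,3-trans, the catalyst pocket selects the alkene face and thus (2R,3S), and because the two OH groups of 7 are equivalent only the 5-OH/7-O-gallate isomer can form; closest known reaction type: chiral N-triflylphosphoramide-catalysed [4+2] cycloadditions of in situ generated o-quinone methides with styrenes and β-substituted styrenes, the new elements being the unsubstituted methide carbon and the enol ester dienophile.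

**Step 7**
Reactants: 15 (2R,3S)-2-[3,4-bis(benzyloxy)phenyl]-5-hydroxychromane-3,7-diyl bis[3,4,5-tris(benzyloxy)benzoate]
Product: 16 target
Conditions: H2 (1 atm), 20 % Pd(OH)2/C, THF–MeOH 4:1, rt; filtration under Ar; Sephadex LH-20
Reagents that add atoms: none
Why: Neutral catalytic hydrogenolysis removes all eight O-benzyl groups, as is standard for galloylated flavan-3-ols, and leaves both esters, the C2–O1 bond and the C2/C3 configuration untouched.

## Compound list

| No. | Name | SMILES | Role |
|---|---|---|---|
| 1 | phloroglucinol | Oc1cc(O)cc(O)c1 | starting material |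
| 2 | N,N-dimethyl(2,4,6-trihydroxybenzylidene)iminium chloride | C[N+](C)=Cc1c(O)cc(O)cc1O.[Cl-] | intermediate (not isolated) |
| 3 | 2,4,6-trihydroxybenzaldehyde | O=Cc1c(O)cc(O)cc1O | intermediate |
| 4 | 3,4,5-tris(benzyloxy)benzoic acid | O=C(O)c1cc(OCc2ccccc2)c(OCc2ccccc2)c(OCc2ccccc2)c1 | starting material |
| 5 | O-[3,4,5-tris(benzyloxy)benzoyl]-N,N'-diisopropylisourea | CC(C)N=C(NC(C)C)OC(=O)c1cc(OCc2ccccc2)c(OCc2ccccc2)c(OCc2ccccc2)c1 | intermediate (not isolated) |
| 6 | 4-formyl-3,5-dihydroxyphenyl 3,4,5-tris(benzyloxy)benzoate | O=Cc1c(O)cc(OC(=O)c2cc(OCc3ccccc3)c(OCc3ccccc3)c(OCc3ccccc3)c2)cc1O | intermediate |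
| 7 | 3,5-dihydroxy-4-(hydroxymethyl)phenyl 3,4,5-tris(benzyloxy)benzoate | OCc1c(O)cc(OC(=O)c2cc(OCc3ccccc3)c(OCc3ccccc3)c(OCc3ccccc3)c2)cc1O | intermediate |
| 8 | 3,4-bis(benzyloxy)benzaldehyde | O=Cc1ccc(OCc2ccccc2)c(OCc2ccccc2)c1 | starting material |
| 9 | bis(pinacolato)borylmethane | CC1(C)OB(CB2OC(C)(C)C(C)(C)O2)OC1(C)C | starting material |
| 10 | lithio-bis(pinacolatoboryl)methane | [Li]C(B1OC(C)(C)C(C)(C)O1)B1OC(C)(C)C(C)(C)O1 | intermediate (not isolated) |
| 11 | lithium 1-[3,4-bis(benzyloxy)phenyl]-2,2-bis(pinacolatoboryl)ethoxide (racemic) | [Li]OC(c1ccc(OCc2ccccc2)c(OCc2ccccc2)c1)C(B1OC(C)(C)C(C)(C)O1)B1OC(C)(C)C(C)(C)O1 | intermediate (not isolated) |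
| 12 | (E)-2-[3,4-bis(benzyloxy)phenyl]ethenylboronic acid pinacol ester | CC1(C)OB(/C=C/c2ccc(OCc3ccccc3)c(OCc3ccccc3)c2)OC1(C)C | intermediate |
| 13 | (E)-2-[3,4-bis(benzyloxy)phenyl]ethenyl 3,4,5-tris(benzyloxy)benzoate | O=C(O/C=C/c1ccc(OCc2ccccc2)c(OCc2ccccc2)c1)c1cc(OCc2ccccc2)c(OCc2ccccc2)c(OCc2ccccc2)c1 | intermediate |
| 14 | 5-hydroxy-4-methylidene-3-oxocyclohexa-1,5-dien-1-yl 3,4,5-tris(benzyloxy)benzoate (o-quinone methide) | C=C1C(=O)C=C(OC(=O)c2cc(OCc3ccccc3)c(OCc3ccccc3)c(OCc3ccccc3)c2)C=C1O | intermediate (not isolated) |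
| 15 | (2R,3S)-2-[3,4-bis(benzyloxy)phenyl]-5-hydroxychromane-3,7-diyl bis[3,4,5-tris(benzyloxy)benzoate] | O=C(Oc1cc(O)c2c(c1)O[C@H](c1ccc(OCc3ccccc3)c(OCc3ccccc3)c1)[C@@H](OC(=O)c1cc(OCc3ccccc3)c(OCc3ccccc3)c(OCc3ccccc3)c1)C2)c1cc(OCc2ccccc2)c(OCc2ccccc2)c(OCc2ccccc2)c1 | intermediate |
| 16 | target, (2R,3S) | O=C(Oc1cc(O)c2c(c1)O[C@H](c1ccc(O)c(O)c1)[C@@H](OC(=O)c1cc(O)c(O)c(O)c1)C2)c1cc(O)c(O)c(O)c1 | target |

## Step count

- Total steps: 7.
- Longest linear sequence: 5 steps (1 → 3 → 6 → 7 → 15 → 16, that is steps 1, 2, 3, 6 and 7).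

## The three steps most likely to fail

**Step 6.**
- Risks:
  - The enantioselectivity is unproven for a methide carbon without a substituent.
  - 14 may oligomerise or alkylate phenolic rings.
  - The acid may hydrolyse 13.
- Fallback: it sets out from 7 and 13 and comes back at 15.
  - It gives up catalyst control and switches to racemic synthesis plus resolution.
  - The same stereospecific trans cycloaddition is run with an achiral trigger (diphenyl phosphate 5 mol % in CH2Cl2, or toluene at 80 °C).
  - This gives 15 together with its mirror image, the (2S,3R)-enantiomer of 15 F1.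
  - The two are separated by preparative SFC on an immobilised amylose tris(3,5-dimethylphenylcarbamate) phase, where the free 5-OH gives a good binding handle.
  - Pure 15 goes on to step 7.

**Step 5.**
- Risks:
  - The pinacol boronate may transmetalate slowly.
  - The electron-rich styryl unit may homocouple, protodeboronate or oxidise.
- Fallback: it sets out from 12 and 4 and comes back at 13. It replaces the metal-mediated C–O coupling with enolate O-acylation.
  - 12 is oxidised with NaBO3·4H2O in THF–H2O to 2-[3,4-bis(benzyloxy)phenyl]acetaldehyde F2.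
  - 4 is converted with oxalyl chloride and cat. DMF into 3,4,5-tris(benzyloxy)benzoyl chloride F3.
  - F2 and F3 are combined with Et3N/DMAP in CH2Cl2 at 0 °C, which gives 13 mixed with the (Z)-enol ester F4.
  - The mixture is equilibrated toward the less hindered E isomer with cat. I2 (or PhSSPh, hν), and 13 is crystallised.

**Step 3.**
- Risks:
  - Over-reduction to the methyl compound through 14.
  - Self-condensation of the very labile 2,6-dihydroxybenzyl alcohol on isolation.
- Fallback: it sets out from 6 and comes back at 15, skipping 7 and 14. The aldehyde oxidation level is carried through the cycloaddition and C4 is deoxygenated afterwards.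
  - 6 is treated with trimethyl orthoformate and the same chiral acid (as the enantiomer that later delivers F7), which gives the dimethyl acetal F5.
  - F5 loses methanol in the flask to give the methoxy-substituted o-quinone methide F6. This species is closer to known asymmetric o-quinone methide catalysis because the methide carbon is now substituted.
  - F6 adds 13 to give the 4-methoxyflavan F7. Its C4 epimers do not matter.
  - Ionic reduction (Et3SiH, BF3·OEt2, CH2Cl2, −78 °C) through the A-ring-stabilised C4 cation gives 15.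

## Further compounds

F1 | step 6 | (2S,3R)-enantiomer of 15 | O=C(Oc1cc(O)c2c(c1)O[C@@H](c1ccc(OCc3ccccc3)c(OCc3ccccc3)c1)[C@H](OC(=O)c1cc(OCc3ccccc3)c(OCc3ccccc3)c(OCc3ccccc3)c1)C2)c1cc(OCc2ccccc2)c(OCc2ccccc2)c(OCc2ccccc2)c1
F2 | step 5 | 2-[3,4-bis(benzyloxy)phenyl]acetaldehyde | O=CCc1ccc(OCc2ccccc2)c(OCc2ccccc2)c1
F3 | step 5 | 3,4,5-tris(benzyloxy)benzoyl chloride | O=C(Cl)c1cc(OCc2ccccc2)c(OCc2ccccc2)c(OCc2ccccc2)c1
F4 | step 5 | (Z)-2-[3,4-bis(benzyloxy)phenyl]ethenyl 3,4,5-tris(benzyloxy)benzoate | O=C(O/C=C\c1ccc(OCc2ccccc2)c(OCc2ccccc2)c1)c1cc(OCc2ccccc2)c(OCc2ccccc2)c(OCc2ccccc2)c1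
F5 | step 3 | 4-(dimethoxymethyl)-3,5-dihydroxyphenyl 3,4,5-tris(benzyloxy)benzoate | COC(OC)c1c(O)cc(OC(=O)c2cc(OCc3ccccc3)c(OCc3ccccc3)c(OCc3ccccc3)c2)cc1O
F6 | step 3 | 5-hydroxy-4-(methoxymethylidene)-3-oxocyclohexa-1,5-dien-1-yl 3,4,5-tris(benzyloxy)benzoate | COC=C1C(=O)C=C(OC(=O)c2cc(OCc3ccccc3)c(OCc3ccccc3)c(OCc3ccccc3)c2)C=C1O
F7 | step 3 | 4-methoxy derivative of 15 with the C2 and C3 centres as in 15 (C4 epimers) | O=C(Oc1cc(O)c2c(c1)O[C@H](c1ccc(OCc3ccccc3)c(OCc3ccccc3)c1)[C@@H](OC(=O)c1cc(OCc3ccccc3)c(OCc3ccccc3)c(OCc3ccccc3)c1)C2OC)c1cc(OCc2ccccc2)c(OCc2ccccc2)c(OCc2ccccc2)c1
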